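**Plan**

1. Retrosynthesis (target numbered as a naphthalen-2(1H)-one: C-1 side chain, C-2 ketone, C-4a ring-fusion H, C-6 CH3/diol, C-8a angular CH3): cut C-1–C-1′ (aldol condensation, hydrogenation) to a ring-A enone and a chiral C6 aldehyde; take the enone back to a 2,4-dione (1,3-carbonyl transposition); cut C-2–C-3 and C-4a–C-8a together, which opens both rings to one acyclic chain; cut that chain at the quaternary C-6 (C–CH3, from an epoxy alcohol) and at a trisubstituted alkene.
2. Enabling feature: in ring A the C-2 carbonyl is β to the quaternary C-8a, so C-8a–C-1–C-2 is a latent alkylidene malonate (electrophilic β-carbon plus acyl carbon), and the opposite carbons C-3–C-4–C-4a are the CH3, C=O and α-CH2 of a methyl ketone. The extra C-4 carbonyl and the extra C-1 ester are temporary activating groups and are removed afterwards.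
3. Forward: the chain is built first; one base operation closes ring B (Michael addition, C-4a–C-8a) and ring A (Claisen condensation, C-2–C-3); decarboxylation and transposition trim ring A; the side chain is joined last.
4. Stereochemistry: C-6 and the ring-diol carbinol come from a Sharpless epoxidation and anti opening with trimethylaluminium; C-8a and C-4a are relayed from C-6 through a chair in the cascade; C-1 is set by hydrogenation anti to the angular methyl; the side-chain carbinol comes from (R)-2-methylglycidol.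

Key step: step 9

Remark: locants in the text are those of the target even where the systematic name of an intermediate numbers the ring differently; the transient stereocentres of 15, 18, 25 and 26 and the alkene geometry of 27 are erased later and are left open.

**Route**

Step 1
Reactants: 1 methyl 3-oxohept-6-enoate
Product: 2 methyl (2E)-3-{[(trifluoromethyl)sulfonyl]oxy}hepta-2,6-dienoate
Conditions: Tf2O, aq. (CH3)4NOH, toluene, 5 °C
Reagents that add atoms: trifluoromethanesulfonic anhydride, O=S(=O)(OS(=O)(=O)C(F)(F)F)C(F)(F)F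
Why: Schotten–Baumann-type O-triflation of the β-keto ester enolate, in which the non-chelating tetramethylammonium counter-ion should favour the open enolate and hence the (E)-enol triflate, placing the butenyl arm cis to the ester as the later steps require.

Step 2
Reactants: 2 methyl (2E)-3-{[(trifluoromethyl)sulfonyl]oxy}hepta-2,6-dienoate; 3 2-(2-bromoethyl)-2-methyl-1,3-dioxolane
Product: 5 methyl (2E)-3-[2-(2-methyl-1,3-dioxolan-2-yl)ethyl]hepta-2,6-dienoate, via dioxolanylethylmagnesium bromide 4 (not isolated)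
Conditions: 3, Mg, THF, 25 °C; then 2, Fe(acac)3 (5 mol %), THF/NMP, −30 °C
Reagents that add atoms: none
Why: Iron-catalysed Kumada-type coupling of an alkyl Grignard reagent with an alkenyl triflate should run with retention of alkene geometry and faster than attack on the ester, giving the stereodefined trisubstituted enoate.

Step 3
Reactants: 5 methyl (2E)-3-[2-(2-methyl-1,3-dioxolan-2-yl)ethyl]hepta-2,6-dienoate
Product: 6 (2E)-3-[2-(2-methyl-1,3-dioxolan-2-yl)ethyl]hepta-2,6-dien-1-ol
Conditions: (i-Bu)2AlH (2.2 equiv), CH2Cl2, −78 °C; aqueous work-up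
Reagents that add atoms: none
Why: Hydride 1,2-reduction of the conjugated ester to the allylic alcohol, which leaves the ketal and both alkenes untouched.

Step 4
Reactants: 6 (2E)-3-[2-(2-methyl-1,3-dioxolan-2-yl)ethyl]hepta-2,6-dien-1-ol
Product: 7 [(2R,3R)-3-(but-3-en-1-yl)-3-[2-(2-methyl-1,3-dioxolan-2-yl)ethyl]oxiran-2-yl]methanol
Conditions: Ti(OiPr)4 (10 mol %), D-(−)-diethyl tartrate (12 mol %), t-BuOOH, 4 Å MS, CH2Cl2, −20 °C
Reagents that add atoms: tert-butyl hydroperoxide, CC(C)(C)OO
Why: Sharpless asymmetric epoxidation, in which the D-(−)-tartrate ligand selects the alkene face that gives the (2R,3R)-epoxide and only the allylic alkene is epoxidised.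

Step 5
Reactants: 7 [(2R,3R)-3-(but-3-en-1-yl)-3-[2-(2-methyl-1,3-dioxolan-2-yl)ethyl]oxiran-2-yl]methanol
Product: 8 (2S,3R)-3-methyl-3-[2-(2-methyl-1,3-dioxolan-2-yl)ethyl]hept-6-ene-1,2-diol
Conditions: Me3Al (3 equiv), hexane/CH2Cl2, 0 °C; aqueous work-up
Reagents that add atoms: trimethylaluminium, C[Al](C)C
Why: Trimethylaluminium opening of a 2,3-epoxy alcohol, in which the aluminium alkoxide directs methyl to the tertiary C-3 with inversion, so the all-carbon quaternary centre (target C-6) and the (S)-carbinol are set stereospecifically from the epoxide.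

Step 6
Reactants: 8 (2S,3R)-3-methyl-3-[2-(2-methyl-1,3-dioxolan-2-yl)ethyl]hept-6-ene-1,2-diol
Product: 10 (5R)-5-[(1S)-1,2-bis(benzyloxy)ethyl]-5-methylnon-8-en-2-one, via bis-benzyl ether ketal 9 (not isolated)
Conditions: NaH, BnBr, Bu4NI (cat.), DMF, 0 → 23 °C; then 2 M HCl, THF, 23 °C
Reagents that add atoms: benzyl bromide, BrCc1ccccc1; water, O
Why: Williamson etherification of both hydroxyls followed by acid hydrolysis of the dioxolane frees the methyl ketone only after the diol is capped, which prevents its intramolecular ketalisation.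

Step 7
Reactants: 10 (5R)-5-[(1S)-1,2-bis(benzyloxy)ethyl]-5-methylnon-8-en-2-one; 11 dimethyl malonate
Product: 12 dimethyl 2-[(5R)-5-[(1S)-1,2-bis(benzyloxy)ethyl]-5-methylnon-8-en-2-ylidene]propanedioate
Conditions: TiCl4, pyridine, THF, 0 → 23 °C
Reagents that add atoms: none
Why: Knoevenagel condensation of the methyl ketone with malonate under TiCl4/pyridine gives the doubly activated tetrasubstituted acceptor, while the terminal alkene and the benzyl ethers are inert.

Step 8
Reactants: 12 dimethyl 2-[(5R)-5-[(1S)-1,2-bis(benzyloxy)ethyl]-5-methylnon-8-en-2-ylidene]propanedioate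
Product: 13 dimethyl 2-[(5S)-5-[(1S)-1,2-bis(benzyloxy)ethyl]-5-methyl-8-oxononan-2-ylidene]propanedioate
Conditions: PdCl2 (10 mol %), CuCl (30 mol %), O2 (1 atm), DMF/H2O 7:1, 23 °C
Reagents that add atoms: water, O; dioxygen, O=O (terminal oxidant, net source of the oxygen atom)
Why: Wacker oxidation converts the monosubstituted alkene into the methyl ketone with Markovnikov selectivity, and the electron-poor tetrasubstituted alkene does not react.

Step 9
Reactants: 13 dimethyl 2-[(5S)-5-[(1S)-1,2-bis(benzyloxy)ethyl]-5-methyl-8-oxononan-2-ylidene]propanedioate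
Product: 16 (4aR,7S,8aS)-7-[(1S)-1,2-bis(benzyloxy)ethyl]-4a,7-dimethylhexahydronaphthalene-1,3(2H,4H)-dione (trans-fused), via Michael adduct 14 (not isolated), via ester dione 15 (not isolated)
Conditions: NaOMe (2.5 equiv), MeOH, 0.02 M, 65 °C; then 2 M aq. KOH, 80 °C; then 2 M HCl to pH 2, 23 °C
Reagents that add atoms: none
Why: Methoxide equilibrates the ketone enolates; the internal enolate adds to the β-carbon of the alkylidene malonate in a 6-(enolexo)-exo-trig Michael addition that closes ring B and creates the quaternary C-8a, and after proton transfer the methyl-side enolate acylates one malonate ester in a 6-(enolendo)-exo-trig Claisen condensation that closes ring A. The sequence is the intramolecular counterpart of the classical Michael–Claisen synthesis of cyclohexane-1,3-diones (dimedone type), including saponification and decarboxylation of the vinylogous β-keto acid in the same flask. Ring B should form through a chair with the bulky bis(benzyloxy)ethyl group of the existing C-6 stereocentre equatorial and the C-6 methyl axial; the malonate unit at C-8a takes the equatorial position (an axial alkylidene malonate would suffer allylic strain against the ring), which leaves the angular methyl axial and anti to the C-6 methyl. C-4a stays epimerisable while it is α to the acetyl group and should settle with the acetyl equatorial, because the axial position is blocked by a 1,3-diaxial clash with the C-6 methyl, so ring A can close only from the trans-diequatorial pair and the ring fusion becomes trans. The step needs regioselectivity between the two enolates, secured by ring size (the methyl-side enolate would have to form an eight-membered ring in the Michael step, and the only Claisen alternative is a four-membered ring), and diastereoselectivity relative to C-6, secured by the size difference between methyl and the bis-ether arm; formation of the stabilised diketonate makes the Claisen step irreversible and protects C-4a.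

Step 10
Reactants: 16 (4aR,7S,8aS)-7-[(1S)-1,2-bis(benzyloxy)ethyl]-4a,7-dimethylhexahydronaphthalene-1,3(2H,4H)-dione
Product: 17 (4aR,7S,8aS)-7-[(1S)-1,2-bis(benzyloxy)ethyl]-3-methoxy-4a,7-dimethyl-4a,5,6,7,8,8a-hexahydronaphthalen-1(4H)-one
Conditions: MeOH, p-TsOH (cat.), 3 Å MS, 23 °C
Reagents that add atoms: methanol, CO
Why: Acid-catalysed enol etherification of the 1,3-dione (first half of a Stork–Danheiser sequence) should place the methoxy group on the less hindered carbonyl carbon (target C-2, flanked by CH2) and keep the carbonyl next to the ring-fusion CH, and the mild conditions should leave C-4a unepimerised.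

Step 11
Reactants: 17 (4aR,7S,8aS)-7-[(1S)-1,2-bis(benzyloxy)ethyl]-3-methoxy-4a,7-dimethyl-4a,5,6,7,8,8a-hexahydronaphthalen-1(4H)-one
Product: 19 (4aR,6S,8aR)-6-[(1S)-1,2-bis(benzyloxy)ethyl]-6,8a-dimethyl-4a,5,6,7,8,8a-hexahydronaphthalen-2(1H)-one, via allylic alcohol 18 (not isolated)
Conditions: LiAlH4, Et2O, 0 °C; then 1 M HCl, THF, 23 °C
Reagents that add atoms: water, O
Why: Stork–Danheiser 1,3-carbonyl transposition, in which 1,2-reduction of the vinylogous ester and acid hydrolysis of the enol ether with loss of water removes the helper oxygen at target C-4 and leaves the ketone at C-2 with a C-3/C-4 alkene.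

Step 12
Reactants: 20 [(2R)-2-methyloxiran-2-yl]methanol; 21 allylmagnesium bromide
Product: 22 (2S)-2-methylhex-5-ene-1,2-diol
Conditions: 21 (2.5 equiv), CuI (10 mol %), THF, −30 → 0 °C; aq. NH4Cl
Reagents that add atoms: none
Why: Copper-catalysed Grignard opening of the epoxide at its CH2 terminus, which does not touch the tertiary stereocentre.

Step 13
Reactants: 22 (2S)-2-methylhex-5-ene-1,2-diol
Product: 23 (4S)-4-(but-3-en-1-yl)-2,2,4-trimethyl-1,3-dioxolane
Conditions: 2,2-dimethoxypropane, PPTS (cat.), CH2Cl2, 23 °C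
Reagents that add atoms: 2,2-dimethoxypropane, COC(C)(C)OC
Why: Acid-catalysed transketalisation protects the 1,2-diol as its acetonide, which is stable to the amide base and hydrogenation used later.

Step 14
Reactants: 23 (4S)-4-(but-3-en-1-yl)-2,2,4-trimethyl-1,3-dioxolane
Product: 24 3-[(4S)-2,2,4-trimethyl-1,3-dioxolan-4-yl]propanal
Conditions: O3, CH2Cl2, −78 °C; then PPh3, −78 → 23 °C
Reagents that add atoms: ozone, [O-][O+]=O
Why: Ozonolysis with reductive work-up cleaves the terminal alkene to the aldehyde and leaves the acetonide intact.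

Step 15
Reactants: 19 (4aR,6S,8aR)-6-[(1S)-1,2-bis(benzyloxy)ethyl]-6,8a-dimethyl-4a,5,6,7,8,8a-hexahydronaphthalen-2(1H)-one; 24 3-[(4S)-2,2,4-trimethyl-1,3-dioxolan-4-yl]propanal
Product: 27 (1Z,4aR,6S,8aS)-6-[(1S)-1,2-bis(benzyloxy)ethyl]-6,8a-dimethyl-1-{3-[(4S)-2,2,4-trimethyl-1,3-dioxolan-4-yl]propylidene}-4a,5,6,7,8,8a-hexahydronaphthalen-2(1H)-one, via aldol adduct 25 (not isolated), via aldol mesylate 26 (not isolated)
Conditions: LiN(i-Pr)2 (1.1 equiv), THF, −78 °C; 24; then MsCl, −78 → 0 °C; then DBU, 23 °C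
Reagents that add atoms: none
Why: Kinetic deprotonation of the enone at the α′-CH2 (C-1) gives the cross-conjugated lithium enolate, and its aldol addition to 24 followed by mesylation and E1cB elimination (aldol condensation) should give the exocyclic enone, whose geometry (Z expected, to avoid allylic strain against C-8a) does not matter.

Step 16
Reactants: 27 (1Z,4aR,6S,8aS)-6-[(1S)-1,2-bis(benzyloxy)ethyl]-6,8a-dimethyl-1-{3-[(4S)-2,2,4-trimethyl-1,3-dioxolan-4-yl]propylidene}-4a,5,6,7,8,8a-hexahydronaphthalen-2(1H)-one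
Product: 29 (1R,4aS,6S,8aS)-6-[(1S)-1,2-dihydroxyethyl]-1-[(4S)-4,5-dihydroxy-4-methylpentyl]-6,8a-dimethyloctahydronaphthalen-2(1H)-one, via acetonide keto diol 28 (not isolated)
Conditions: H2 (3 atm), Pd/C, EtOAc/EtOH, 23 °C; filter; then 1 M aq. HCl, THF, 23 °C
Reagents that add atoms: none
Why: Heterogeneous hydrogenation saturates both enone alkenes and hydrogenolyses the benzyl ethers, delivering hydrogen to C-1 from the face opposite the axial angular methyl so that the side chain ends equatorial (also the more stable α-epimer), and aqueous acid then removes the acetonide.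

**Compound list**

1 | methyl 3-oxohept-6-enoate | COC(=O)CC(=O)CCC=C | starting material
2 | methyl (2E)-3-{[(trifluoromethyl)sulfonyl]oxy}hepta-2,6-dienoate | COC(=O)/C=C(/OS(=O)(=O)C(F)(F)F)CCC=C | intermediate
3 | 2-(2-bromoethyl)-2-methyl-1,3-dioxolane | CC1(CCBr)OCCO1 | starting material
4 | [2-(2-methyl-1,3-dioxolan-2-yl)ethyl]magnesium bromide | CC1(CC[Mg]Br)OCCO1 | intermediate
5 | methyl (2E)-3-[2-(2-methyl-1,3-dioxolan-2-yl)ethyl]hepta-2,6-dienoate | COC(=O)/C=C(/CCC1(C)OCCO1)CCC=C | intermediate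
6 | (2E)-3-[2-(2-methyl-1,3-dioxolan-2-yl)ethyl]hepta-2,6-dien-1-ol | OC/C=C(/CCC1(C)OCCO1)CCC=C | intermediate
7 | [(2R,3R)-3-(but-3-en-1-yl)-3-[2-(2-methyl-1,3-dioxolan-2-yl)ethyl]oxiran-2-yl]methanol | OC[C@H]1O[C@]1(CCC=C)CCC2(C)OCCO2 | intermediate
8 | (2S,3R)-3-methyl-3-[2-(2-methyl-1,3-dioxolan-2-yl)ethyl]hept-6-ene-1,2-diol | OC[C@@H](O)[C@](C)(CCC=C)CCC1(C)OCCO1 | intermediate
9 | 2-[(3R,4S)-4,5-bis(benzyloxy)-3-(but-3-en-1-yl)-3-methylpentyl]-2-methyl-1,3-dioxolane | c1ccccc1COC[C@@H](OCc2ccccc2)[C@](C)(CCC=C)CCC3(C)OCCO3 | intermediate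
10 | (5R)-5-[(1S)-1,2-bis(benzyloxy)ethyl]-5-methylnon-8-en-2-one | c1ccccc1COC[C@@H](OCc2ccccc2)[C@](C)(CCC=C)CCC(C)=O | intermediate
11 | dimethyl malonate | COC(=O)CC(=O)OC | starting material
12 | dimethyl 2-[(5R)-5-[(1S)-1,2-bis(benzyloxy)ethyl]-5-methylnon-8-en-2-ylidene]propanedioate | c1ccccc1COC[C@@H](OCc2ccccc2)[C@](C)(CCC=C)CCC(C)=C(C(=O)OC)C(=O)OC | intermediate
13 | dimethyl 2-[(5S)-5-[(1S)-1,2-bis(benzyloxy)ethyl]-5-methyl-8-oxononan-2-ylidene]propanedioate | c1ccccc1COC[C@@H](OCc2ccccc2)[C@](C)(CCC(C)=O)CCC(C)=C(C(=O)OC)C(=O)OC | intermediate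
14 | dimethyl 2-[(1S,2S,4S)-2-acetyl-4-[(1S)-1,2-bis(benzyloxy)ethyl]-1,4-dimethylcyclohexyl]propanedioate | CC(=O)[C@H]1C[C@@](C)([C@H](OCc2ccccc2)COCc2ccccc2)CC[C@]1(C)C(C(=O)OC)C(=O)OC | intermediate
15 | methyl (4aS,6S,8aS)-6-[(1S)-1,2-bis(benzyloxy)ethyl]-6,8a-dimethyl-2,4-dioxodecahydronaphthalene-1-carboxylate (C-1 epimers, enolised) | COC(=O)C1C(=O)CC(=O)[C@H]2C[C@@](C)([C@H](OCc3ccccc3)COCc3ccccc3)CC[C@@]21C | intermediate
16 | (4aR,7S,8aS)-7-[(1S)-1,2-bis(benzyloxy)ethyl]-4a,7-dimethylhexahydronaphthalene-1,3(2H,4H)-dione | C1C(=O)CC(=O)[C@H]2C[C@@](C)([C@H](OCc3ccccc3)COCc3ccccc3)CC[C@@]21C | intermediate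
17 | (4aR,7S,8aS)-7-[(1S)-1,2-bis(benzyloxy)ethyl]-3-methoxy-4a,7-dimethyl-4a,5,6,7,8,8a-hexahydronaphthalen-1(4H)-one | C1C(OC)=CC(=O)[C@H]2C[C@@](C)([C@H](OCc3ccccc3)COCc3ccccc3)CC[C@@]21C | intermediate
18 | (4aR,7S,8aS)-7-[(1S)-1,2-bis(benzyloxy)ethyl]-3-methoxy-4a,7-dimethyl-1,4,4a,5,6,7,8,8a-octahydronaphthalen-1-ol (carbinol epimers) | C1C(OC)=CC(O)[C@H]2C[C@@](C)([C@H](OCc3ccccc3)COCc3ccccc3)CC[C@@]21C | intermediate
19 | (4aR,6S,8aR)-6-[(1S)-1,2-bis(benzyloxy)ethyl]-6,8a-dimethyl-4a,5,6,7,8,8a-hexahydronaphthalen-2(1H)-one | C1C(=O)C=C[C@H]2C[C@@](C)([C@H](OCc3ccccc3)COCc3ccccc3)CC[C@@]21C | intermediate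
20 | [(2R)-2-methyloxiran-2-yl]methanol | C[C@@]1(CO)CO1 | starting material
21 | allylmagnesium bromide | C=CC[Mg]Br | starting material
22 | (2S)-2-methylhex-5-ene-1,2-diol | C[C@@](O)(CO)CCC=C | intermediate
23 | (4S)-4-(but-3-en-1-yl)-2,2,4-trimethyl-1,3-dioxolane | C[C@]1(CCC=C)COC(C)(C)O1 | intermediate
24 | 3-[(4S)-2,2,4-trimethyl-1,3-dioxolan-4-yl]propanal | C[C@]1(CCC=O)COC(C)(C)O1 | intermediate
25 | (4aR,6S,8aS)-6-[(1S)-1,2-bis(benzyloxy)ethyl]-1-{1-hydroxy-3-[(4S)-2,2,4-trimethyl-1,3-dioxolan-4-yl]propyl}-6,8a-dimethyl-4a,5,6,7,8,8a-hexahydronaphthalen-2(1H)-one (epimers at C-1 and at the carbinol carbon) | C[C@]1(CCC(O)C2C(=O)C=C[C@H]3C[C@@](C)([C@H](OCc4ccccc4)COCc4ccccc4)CC[C@@]32C)COC(C)(C)O1 | intermediate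
26 | methanesulfonate of 25 (same epimer mixture) | C[C@]1(CCC(OS(C)(=O)=O)C2C(=O)C=C[C@H]3C[C@@](C)([C@H](OCc4ccccc4)COCc4ccccc4)CC[C@@]32C)COC(C)(C)O1 | intermediate
27 | (1Z,4aR,6S,8aS)-6-[(1S)-1,2-bis(benzyloxy)ethyl]-6,8a-dimethyl-1-{3-[(4S)-2,2,4-trimethyl-1,3-dioxolan-4-yl]propylidene}-4a,5,6,7,8,8a-hexahydronaphthalen-2(1H)-one | C[C@]1(CC/C=C2\C(=O)C=C[C@H]3C[C@@](C)([C@H](OCc4ccccc4)COCc4ccccc4)CC[C@@]32C)COC(C)(C)O1 | intermediate
28 | (1R,4aS,6S,8aS)-6-[(1S)-1,2-dihydroxyethyl]-6,8a-dimethyl-1-{3-[(4S)-2,2,4-trimethyl-1,3-dioxolan-4-yl]propyl}octahydronaphthalen-2(1H)-one | C[C@]1(CCC[C@H]2C(=O)CC[C@H]3C[C@@](C)([C@H](O)CO)CC[C@@]32C)COC(C)(C)O1 | intermediate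
29 | (1R,4aS,6S,8aS)-6-[(1S)-1,2-dihydroxyethyl]-1-[(4S)-4,5-dihydroxy-4-methylpentyl]-6,8a-dimethyloctahydronaphthalen-2(1H)-one | C[C@@](O)(CO)CCC[C@H]1C(=O)CC[C@H]2C[C@@](C)([C@H](O)CO)CC[C@@]21C | target

**Totals**

Total step count: 16. Longest linear sequence: 13 steps (steps 1–11, 15, 16, from methyl 3-oxohept-6-enoate).

**Steps most likely to fail**

Step 9. The conjugate addition has to build a quaternary carbon on a tetrasubstituted acceptor, and its facial selectivity relative to C-6 rests on a modest size difference between methyl and the bis-ether arm. Under equilibrating base the result could be a mixture of ring-fusion or C-6 diastereomers, or incomplete ring-A closure. The fallback separates the two bond formations and sets out from 13. Secondary-amine catalysis (pyrrolidine, AcOH, CH2Cl2) should effect the intramolecular Michael addition through the enamine and allow 14 to be isolated and freed from minor diastereomers. Krapcho demethoxycarbonylation (LiCl, wet DMSO, 150 °C) would then give methyl 2-[(1R,2S,4S)-2-acetyl-4-[(1S)-1,2-bis(benzyloxy)ethyl]-1,4-dimethylcyclohexyl]acetate F1. A separate Claisen (Dieckmann-type) cyclisation of F1 with t-BuOK in THF closes ring A without any decarboxylation and comes back to the route at 16.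

Step 10. O-Methylation may occur at the wrong carbonyl oxygen, or the acid may epimerise the ring-fusion CH next to the remaining carbonyl; either would send the transposition of step 11 to the wrong ketone or the wrong ring fusion. The fallback makes the regiochemistry irrelevant and sets out from 16. Oxalyl chloride with catalytic DMF in CH2Cl2 should give the two separable β-chloro enones, (4aR,7S,8aS)-7-[(1S)-1,2-bis(benzyloxy)ethyl]-3-chloro-4a,7-dimethyl-4a,5,6,7,8,8a-hexahydronaphthalen-1(4H)-one F2 and (4aS,6S,8aR)-6-[(1S)-1,2-bis(benzyloxy)ethyl]-4-chloro-6,8a-dimethyl-4a,5,6,7,8,8a-hexahydronaphthalen-2(1H)-one F3. F2 undergoes addition–elimination with NaOMe in MeOH at the chlorine-bearing carbon and comes back at 17. F3 is reduced with zinc–silver couple in MeOH (or Zn, AcOH) to the enone and comes back at 19.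

Step 15. The α′-enolate is flanked by the quaternary C-8a, so the reversible aldol addition may stall, γ-deprotonation may compete, or retro-aldol cleavage may occur during the elimination. The fallback replaces the condensation by an irreversible C-alkylation and sets out from 24 and 19. NaBH4 in MeOH reduces 24 to 3-[(4S)-2,2,4-trimethyl-1,3-dioxolan-4-yl]propan-1-ol F4, and I2, PPh3 and imidazole convert it into (4S)-4-(3-iodopropyl)-2,2,4-trimethyl-1,3-dioxolane F5. Alkylation of the lithium enolate of 19 (LiN(i-Pr)2, THF/DMPU) with F5 should give (4aR,6S,8aS)-6-[(1S)-1,2-bis(benzyloxy)ethyl]-6,8a-dimethyl-1-{3-[(4S)-2,2,4-trimethyl-1,3-dioxolan-4-yl]propyl}-4a,5,6,7,8,8a-hexahydronaphthalen-2(1H)-one F6 as C-1 epimers. Hydrogenation as in step 16, then NaOMe/MeOH equilibration of C-1 to the equatorial epimer, comes back at 28; the acid treatment of step 16 then gives 29.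

Further compounds
F1 | step 9 | methyl 2-[(1R,2S,4S)-2-acetyl-4-[(1S)-1,2-bis(benzyloxy)ethyl]-1,4-dimethylcyclohexyl]acetate | CC(=O)[C@H]1C[C@@](C)([C@H](OCc2ccccc2)COCc2ccccc2)CC[C@]1(C)CC(=O)OC
F2 | step 10 | (4aR,7S,8aS)-7-[(1S)-1,2-bis(benzyloxy)ethyl]-3-chloro-4a,7-dimethyl-4a,5,6,7,8,8a-hexahydronaphthalen-1(4H)-one | C1C(Cl)=CC(=O)[C@H]2C[C@@](C)([C@H](OCc3ccccc3)COCc3ccccc3)CC[C@@]21C
F3 | step 10 | (4aS,6S,8aR)-6-[(1S)-1,2-bis(benzyloxy)ethyl]-4-chloro-6,8a-dimethyl-4a,5,6,7,8,8a-hexahydronaphthalen-2(1H)-one | C1C(=O)C=C(Cl)[C@H]2C[C@@](C)([C@H](OCc3ccccc3)COCc3ccccc3)CC[C@@]21C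
F4 | step 15 | 3-[(4S)-2,2,4-trimethyl-1,3-dioxolan-4-yl]propan-1-ol | C[C@]1(CCCO)COC(C)(C)O1
F5 | step 15 | (4S)-4-(3-iodopropyl)-2,2,4-trimethyl-1,3-dioxolane | C[C@]1(CCCI)COC(C)(C)O1
F6 | step 15 | (4aR,6S,8aS)-6-[(1S)-1,2-bis(benzyloxy)ethyl]-6,8a-dimethyl-1-{3-[(4S)-2,2,4-trimethyl-1,3-dioxolan-4-yl]propyl}-4a,5,6,7,8,8a-hexahydronaphthalen-2(1H)-one (C-1 epimers) | C[C@]1(CCCC2C(=O)C=C[C@H]3C[C@@](C)([C@H](OCc4ccccc4)COCc4ccccc4)CC[C@@]32C)COC(C)(C)O1
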